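**Retrosynthetic overview**
- The target is a head-to-tail dimer of two 12-methoxyabieta-8,11,13-triene halves (A and B). A 1,4-dioxane links them through C7–O–C6' and C6–O–C7'; all four ring-B oxygens are equatorial (6α, 7β).
- Key disconnection: the C6–C7 bond of half A together with the O(on C7)–C6' bond. This leads to vinyl acetal 9, in which the C7 oxygen still bridges C7H2 and the acetal carbon C6 (a seven-membered oxa-homo ring B), and C6 is bonded through oxygen to C7' of the 6',7'-enol ether of half B.
- Enabling feature: C7 is benzylic, para to the C12 methoxy group, and adjacent to the oxygen-bearing C6. The C6–C7/C7–O array is therefore the 1,2-shift isomer of a benzyl acetal, and the C6'=C7' enol ether of half B (from the 7-ketone) can accept the oxygen radical released by that shift.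
- 9 comes from O-alkylation of the enolate of 7-ketone 3 with the chloro ether of lactol 6; 6 comes from 6,7-seco-dialdehyde 5. Both halves derive from ferruginol.
- Ring order: rings A and C come from the chiral pool; ring B of half A is cleaved and then, in the key step, re-formed first, with the dioxane closing second.

Key step: step 7

Assumption: natural (+)-ferruginol (1), a catalogue natural product of the (5S,10S)-abietane series, is the single chiral starting material for both halves.

Step 1
Reactants: 1 (+)-ferruginol
Product: 2 ferruginol methyl ether (12-methoxyabieta-8,11,13-triene)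
Conditions: MeI, K2CO3, acetone, reflux
Reagents that add atoms: iodomethane, CI
Why: Williamson ether synthesis on the phenol, with no stereocenter touched.

Step 2
Reactants: 2 ferruginol methyl ether
Product: 3 sugiol methyl ether (12-methoxyabieta-8,11,13-trien-7-one)
Conditions: CrO3, AcOH–H2O, rt
Reagents that add atoms: chromium trioxide, O=[Cr](=O)=O
Why: Benzylic oxidation with CrO3 should select the ring-B methylene C7, which is para to the methoxy group and less hindered than the isopropyl methine, and creates no stereocenter.

Step 3
Reactants: 2 ferruginol methyl ether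
Product: 4 12-methoxyabieta-6,8,11,13-tetraene
Conditions: DDQ (1.1 equiv), toluene, 80 °C
Reagents that add atoms: none
Why: DDQ dehydrogenation by hydride abstraction from the para-methoxy-activated benzylic C7 and loss of H6 should give the conjugated 6,7-alkene without touching C5 or C10.

Step 4
Reactants: 4 12-methoxyabieta-6,8,11,13-tetraene
Product: 5 12-methoxy-6,7-secoabieta-8,11,13-triene-6,7-dial
Conditions: O3, CH2Cl2–MeOH, pyridine, −78 °C (indicator dye end point); then Me2S, −78 °C to rt
Reagents that add atoms: ozone, [O-][O+]=O
Why: Ozonolysis with reductive work-up should cleave the electron-rich styrene-type C6=C7 bond much faster than the anisole ring, and the cold neutral conditions leave C5 (now α to a formyl group) and C10 unchanged.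

Step 5
Reactants: 5 seco-dialdehyde
Product: 6 seven-membered lactol (oxygen bridges C7H2 and C6H(OH); anomeric mixture)
Conditions: LiAlH(Ot-Bu)3 (1.05 equiv), THF, −78 °C; aq. potassium sodium tartrate
Reagents that add atoms: none
Why: Chemoselective hydride reduction, in which the bulky hydride should reach the aryl formyl group far faster than the C6 formyl group (on a carbon flanked by the quaternary C4 and C10), after which the benzylic alcohol closes on the neighbouring aldehyde to the lactol, whose anomeric center is of no consequence.

Step 6
Reactants: 6 seven-membered lactol; 3 sugiol methyl ether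
Product: 9 vinyl acetal (C6 acetal carbon of half A bonded to the enol oxygen on C7' of half B), via chloro ether 7 (not isolated), via potassium enolate 8 (not isolated)
Conditions: 6, 1-chloro-N,N,2-trimethylprop-1-en-1-amine, CH2Cl2, 0 °C; separately 3, KN(SiMe3)2, THF–DMPU, −78 °C; combine, −78 to 0 °C; Et3N-treated silica
Reagents that add atoms: none
Why: O-Alkylation of a potassium enolate by a hard α-chloro ether (the way alkoxymethyl enol ethers are made) should beat C-alkylation because C6' is shielded by ring A and its axial methyl groups, and the acetal carbon forms as an anomeric mixture that is irrelevant because it becomes a planar radical in step 7.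

Step 7
Reactants: 9 vinyl acetal
Product: 12 target dimer (CNP0327150.1), via seco-aldehyde C6 radical 10 (not isolated), via ring-B alkoxy radical 11 (not isolated)
Conditions: (t-BuO)3SiSH (10 mol %), 2,2-bis(tert-butylperoxy)butane (10 mol %, in portions), 2,4,6-collidine (10 mol %), degassed octane, 0.02 M, reflux (125 °C)
Reagents that add atoms: none
Why: Proposed new method: a thiol-mediated radical chain in which the silanethiyl radical abstracts a benzylic hydrogen from C7 of half A, the C7 radical undergoes β-scission of the O–C6 acetal bond to give the aryl aldehyde and the α-alkoxy C6 radical 10, 10 adds to the formyl carbon (6-exo-trig, closing ring B) to give alkoxy radical 11, 11 adds to C6' of the enol ether (6-endo-trig, closing the 1,4-dioxane), and the benzylic α-alkoxy C7' radical takes hydrogen from the thiol to carry the chain, so that the step is a pure isomerization. The closest known reaction types are the thiol-catalysed radical-chain redox rearrangement of benzylidene acetals and cyclization of unsaturated acetals (polarity-reversal catalysis), the radical-pair course of the 1,2-Wittig rearrangement of acetals, 6-exo radical cyclization onto aldehydes, and alkoxy-radical addition to enol ethers. C6 should take its oxygen equatorial (α) because an axial C6 substituent would clash with the axial methyl groups on C4 and C10, and because C–C closure is reversible only the alkoxy radical that can reach the enol ether is drained; the oxygen should add to C6' from the α face because the β face of half B is blocked by the same two axial methyl groups. The benzylic centers C7 and C7' should end trans-diequatorial because hydrogen delivery to C7' is axial from the α face and because reversible thiyl hydrogen abstraction at these benzylic ether positions lets them settle in the all-trans, doubly trans-fused dioxane. The selectivity needed is abstraction at C7–H rather than at the acetal C6–H or irreversible thiyl addition to the alkene (secured by the weak, hydridic, para-methoxybenzylic C7–H bond, by the two quaternary carbons shielding C6–H, and by the reversibility of thiyl addition to a trisubstituted enol ether), and ring closure of 10 faster than its reduction (secured by the low stationary thiol concentration and the proximity of the just-released formyl group).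

**Compound list**
1 | (+)-ferruginol, (5S,10S)-abieta-8,11,13-trien-12-ol (5α-H, 10β-CH3) | Oc1cc2c(cc1C(C)C)CC[C@H]1C(C)(C)CCC[C@]21C | starting material
2 | ferruginol methyl ether, 12-methoxyabieta-8,11,13-triene | COc1cc2c(cc1C(C)C)CC[C@H]1C(C)(C)CCC[C@]21C | intermediate
3 | sugiol methyl ether, 12-methoxyabieta-8,11,13-trien-7-one | COc1cc2c(cc1C(C)C)C(=O)C[C@H]1C(C)(C)CCC[C@]21C | intermediate
4 | 12-methoxyabieta-6,8,11,13-tetraene | COc1cc2c(cc1C(C)C)C=C[C@H]1C(C)(C)CCC[C@]21C | intermediate
5 | 12-methoxy-6,7-secoabieta-8,11,13-triene-6,7-dial (5α-H, 10β-CH3) | COc1cc([C@]2(C)[C@@H](C=O)C(C)(C)CCC2)c(C=O)cc1C(C)C | intermediate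
6 | lactol of 7-hydroxy-12-methoxy-6,7-secoabieta-8,11,13-trien-6-al (seven-membered ring C7H2–O–C6H(OH), anomeric mixture) | COc1cc2c(cc1C(C)C)COC(O)[C@H]1C(C)(C)CCC[C@]21C | intermediate
7 | C6 chloro ether of lactol 6 (anomeric mixture) | COc1cc2c(cc1C(C)C)COC(Cl)[C@H]1C(C)(C)CCC[C@]21C | intermediate
8 | potassium 12-methoxyabieta-6,8,11,13-tetraen-7-olate | COc1cc2c(cc1C(C)C)C([O-])=C[C@H]1C(C)(C)CCC[C@]21C.[K+] | intermediate
9 | vinyl acetal: C6 of the oxa-homo ring B of half A carries the ring oxygen (to C7H2) and the enol oxygen on C7' of 12-methoxyabieta-6,8,11,13-tetraene (half B); anomeric mixture at C6 | COc1cc2c(cc1C(C)C)COC(OC3=C[C@H]4C(C)(C)CCC[C@]4(C)c4cc(OC)c(C(C)C)cc43)[C@H]1C(C)(C)CCC[C@]21C | intermediate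
10 | seco-aldehyde C6 radical (aryl aldehyde at C7, α-alkoxy radical at C6 bearing the enol ether of half B) | COc1cc([C@]2(C)[C@@H]([CH]OC3=C[C@H]4C(C)(C)CCC[C@]4(C)c4cc(OC)c(C(C)C)cc43)C(C)(C)CCC2)c(C=O)cc1C(C)C | intermediate
11 | ring-B alkoxy radical (ring B of half A closed; 7β-O radical, 6α-enol ether) | COc1cc2c(cc1C(C)C)[C@@H]([O])[C@H](OC3=C[C@H]4C(C)(C)CCC[C@]4(C)c4cc(OC)c(C(C)C)cc43)[C@H]1C(C)(C)CCC[C@]21C | intermediate
12 | target dimer: two 12-methoxyabieta-8,11,13-triene units joined by a 1,4-dioxane through C7β–O–C6'α and C6α–O–C7'β | COc1cc2c(cc1C(C)C)[C@H]1O[C@H]3[C@H](O[C@@H]1[C@H]1C(C)(C)CCC[C@]21C)c1cc(C(C)C)c(OC)cc1[C@@]1(C)CCCC(C)(C)[C@H]31 | target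

**Step count and risks**
Total steps: 7. Longest linear sequence: 6 (steps 1, 3, 4, 5, 6, 7); step 2 is the one-step branch to half B.

Steps most likely to fail:

1. Step 7 (Proposed new method). The chain may be cut short by hydrogen transfer to the ring-opened C6 radical before it closes onto the aldehyde, or by hydrogen abstraction at the wrong site. The fallback uses known chemistry, sets out from 9 and comes back at 12. Treating 9 with n-BuLi in THF (−78 to −30 °C) should effect the 1,2-Wittig ring contraction of the benzyl acetal (deprotonation at C7, migration of the acetal carbon C6 from oxygen to carbon) and give, after aqueous work-up, the 7β-hydroxy 6α-enol ether F1. Irradiating this with 9-mesityl-10-methylacridinium tetrafluoroborate (cat.) and a thiol hydrogen donor in 1,2-dichloroethane (blue LEDs) should then close the dioxane by photoredox anti-Markovnikov hydroetherification of the enol ether, giving 12.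

2. Step 6. The ambident enolate may be alkylated at carbon, or the chloro ether may lose HCl faster than it is captured. The fallback sets out from 3 (with chloro ether 7 made from 6 as before) and comes back at 9. Aerobic dehydrogenation of 3 (Pd(O2CCF3)2 cat., DMSO, O2, AcOH, 80 °C) gives 12-methoxyabieta-5,8,11,13-tetraen-7-one F2. Luche reduction (NaBH4, CeCl3·7H2O, MeOH, −40 °C; hydride from the α face, away from the C10 methyl) gives 12-methoxyabieta-5,8,11,13-tetraen-7β-ol F3. This non-ambident alcohol is alkylated by 7 with i-Pr2NEt in CH2Cl2 to the allyl acetal F4. KOt-Bu (cat.) in DMSO then moves the double bond into conjugation with the arene and the oxygen (C5 reprotonated from the α face), giving 9.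

3. Step 5. Chemoselectivity between the two formyl groups may be lost (reduction of the aliphatic aldehyde or over-reduction). The fallback sets out from 5 and comes back at 6. NaBH4 in MeOH reduces both aldehydes to the 6,7-seco-6,7-diol F5. t-BuMe2SiCl and imidazole silylate only the less hindered benzylic hydroxyl, giving the silyl ether F6. Dess–Martin periodinane oxidizes the remaining neopentyl-type alcohol to the silyloxy aldehyde F7. Bu4NF in THF then frees the benzylic alcohol, which closes to lactol 6.

Further compounds
F1 | step 7 | 6α-[(12-methoxyabieta-6,8,11,13-tetraen-7-yl)oxy]-12-methoxyabieta-8,11,13-trien-7β-ol | COc1cc2c(cc1C(C)C)[C@@H](O)[C@H](OC3=C[C@H]4C(C)(C)CCC[C@]4(C)c4cc(OC)c(C(C)C)cc43)[C@H]1C(C)(C)CCC[C@]21C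
F2 | step 6 | 12-methoxyabieta-5,8,11,13-tetraen-7-one | COc1cc2c(cc1C(C)C)C(=O)C=C1C(C)(C)CCC[C@]21C
F3 | step 6 | 12-methoxyabieta-5,8,11,13-tetraen-7β-ol | COc1cc2c(cc1C(C)C)[C@@H](O)C=C1C(C)(C)CCC[C@]21C
F4 | step 6 | allyl acetal: C6 acetal carbon of half A bonded to the 7'β-oxygen of 12-methoxyabieta-5,8,11,13-tetraene | COc1cc2c(cc1C(C)C)COC(O[C@H]3C=C4C(C)(C)CCC[C@]4(C)c4cc(OC)c(C(C)C)cc43)[C@H]1C(C)(C)CCC[C@]21C
F5 | step 5 | 12-methoxy-6,7-secoabieta-8,11,13-triene-6,7-diol | COc1cc([C@]2(C)[C@@H](CO)C(C)(C)CCC2)c(CO)cc1C(C)C
F6 | step 5 | 7-(tert-butyldimethylsilyloxy)-12-methoxy-6,7-secoabieta-8,11,13-trien-6-ol | COc1cc([C@]2(C)[C@@H](CO)C(C)(C)CCC2)c(CO[Si](C)(C)C(C)(C)C)cc1C(C)C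
F7 | step 5 | 7-(tert-butyldimethylsilyloxy)-12-methoxy-6,7-secoabieta-8,11,13-trien-6-al | COc1cc([C@]2(C)[C@@H](C=O)C(C)(C)CCC2)c(CO[Si](C)(C)C(C)(C)C)cc1C(C)C
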